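**Strategy.** Everything rests on disconnecting both rings of the labdane at C1–C2 and C9–C10. In ring A, C2 is an oxygen-bearing carbon flanked by the C1 and C3 methylenes, and in ring B the C8=C17 methylene sits next to C9. So an ynol silyl ether (C3≡C2–O) on the C4 gem-dimethyl carbon, protonated to a ketenium ion, can be attacked by an isopropenyl group (C10=C1), and the C10 cation trapped by an allylsilane. One operation closes rings A and B, sets C9 and C10 from the C5 centre, and installs the C2 carbonyl and the exocyclic alkene. The precursor is acyclic: one stereocentre (C5) carrying the siloxyalkyne arm, the isopropenyl group and the allylsilane–(Z)-enoate chain.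

Key step: step 15

**Remarks on the chemistry (assumptions and design choices)**
- Labdane numbering (C17 = methylene carbon, C20 = angular methyl) is used for every intermediate. The target is (2R,5S,9S,10S,13Z); the 2β-acetate is axial and syn to C20.
- Assumption: the cobalt-stabilised propargylic cation adds to the chelated (Z)-boron enolate on the face opposite the benzyl group, in the sense of an enolate alkylation. The (R)-auxiliary then gives the (S)-acyl centre that becomes C5.
- Addition of the alkene to the ketenium ion gives a neutral enol silyl ether, and the terminator expels Me3Si+, not H+. The acid is therefore stoichiometric and the C2 ketone appears only on desilylation in the work-up.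
- C15 passes through ynolate formation and cyclisation as a silyl ester made from the free acid. A methyl 3-methylalk-2-enoate would not survive acetylide generation (γ-deprotonation, loss of 13Z). Compounds 28 and 30 are therefore the silyl-ester form of the ynol-ether precursor and the free-acid form of the 2-oxo bicycle, and no ester hydrolysis is needed after the key step.
- The alkyne is C-silylated from step 5 to step 13 so that no acidic C–H meets the organolithium, nickel and palladium steps.
- The 13Z alkene comes from the (Z)-β-iodo enoate with retention; cuprate addition of the chain to the ynoate would give 13E.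

**Route**

Step 1
Reactants: 1 2-methylbut-3-yn-2-ol
Product: 2 hexacarbonyl[μ-(2-methylbut-3-yn-2-ol)]dicobalt
Conditions: Co2(CO)8, CH2Cl2, rt
Reagents that add atoms: dicobalt octacarbonyl, O=C=[Co](=C=O)(=C=O)(=C=O)[Co](=C=O)(=C=O)(=C=O)=C=O
Why: Complexation of an alkyne by Co2(CO)8 with loss of two CO is the standard entry to Nicholas chemistry and should be essentially quantitative.

Step 2
Reactants: 3 (4R)-4-benzyl-1,3-oxazolidin-2-one; 4 4-chlorobutanoyl chloride
Product: 5 (4R)-4-benzyl-3-(4-chlorobutanoyl)-1,3-oxazolidin-2-one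
Conditions: n-BuLi, THF, −78 °C; then 4, −78 → 0 °C
Reagents that add atoms: none
Why: N-Acylation of the lithiated oxazolidinone by an acid chloride is routine, and the primary chloride is inert at this temperature.

Step 3
Reactants: 5 (4R)-4-benzyl-3-(4-chlorobutanoyl)-1,3-oxazolidin-2-one; 2 hexacarbonyl[μ-(2-methylbut-3-yn-2-ol)]dicobalt
Product: 8 (4R)-4-benzyl-3-[(2S)-2-(2-chloroethyl)-3,3-dimethylpent-4-ynoyl]-1,3-oxazolidin-2-one, via boron enolate 6 (not isolated), via cobalt-complexed adduct 7 (not isolated)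
Conditions: Bu2BOTf, i-Pr2NEt, CH2Cl2, 0 °C; then 2, Bu2BOTf, −78 → 0 °C; crude 7: (NH4)2Ce(NO3)6, acetone, 0 °C
Reagents that add atoms: none
Why: Nicholas reaction of a chiral boron enolate: excess borane triflate ionises the tertiary propargylic alcohol complex to the Co2(CO)6-stabilised cation, which attacks the chelated (Z)-enolate anti to the benzyl group and sets C5 (2S in 8), and Ce(IV) then releases the alkyne.

Step 4
Reactants: 8 (4R)-4-benzyl-3-[(2S)-2-(2-chloroethyl)-3,3-dimethylpent-4-ynoyl]-1,3-oxazolidin-2-one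
Product: 10 (3S)-3-(2-methylbut-3-yn-2-yl)oxolan-2-one, via chloro acid 9 (not isolated)
Conditions: LiOH, H2O2, THF/H2O, 0 °C; Na2SO3; removal of 3 by extraction; aqueous phase 50 °C; then 1 M HCl, rt
Reagents that add atoms: hydrogen peroxide (as LiOOH), OO
Why: Hydroperoxide cleaves the hindered imide at the exocyclic carbonyl without touching C5, and the γ-chloro carboxylate then closes to the butyrolactone by 5-exo-tet displacement (any hydroxy acid relactonises on acidification), which turns the chloride into the C7 oxygen handle.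

Step 5
Reactants: 10 (3S)-3-(2-methylbut-3-yn-2-yl)oxolan-2-one
Product: 12 (3S)-2-methyl-3-[2-methyl-4-(trimethylsilyl)but-3-yn-2-yl]oxolan-2-ol (anomers; ring-chain tautomer of the γ-hydroxy methyl ketone), via bis-silylated lactol 11 (not isolated)
Conditions: MeLi (2.2 equiv), THF, −78 °C; TMSCl, −78 → 0 °C; 0.5 M HCl work-up
Reagents that add atoms: methyllithium, [Li]C; chlorotrimethylsilane, C[Si](C)(C)Cl
Why: Addition of methyllithium to a lactone stops at the lactolate while the second equivalent deprotonates the alkyne, silylation caps both anions, and the acidic work-up removes only the O-silyl group, so the methyl ketone (as its lactol) and the C-silyl alkyne arise in one flask.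

Step 6
Reactants: 12 (3S)-2-methyl-3-[2-methyl-4-(trimethylsilyl)but-3-yn-2-yl]oxolan-2-ol
Product: 13 (3R)-4,4-dimethyl-3-(prop-1-en-2-yl)-6-(trimethylsilyl)hex-5-yn-1-ol
Conditions: Ph3PCH3Br, NaHMDS, THF, 0 → 50 °C
Reagents that add atoms: methylidenetriphenylphosphorane (from methyltriphenylphosphonium bromide), C=P(c1ccccc1)(c1ccccc1)c1ccccc1
Why: Wittig methylenation of the open hydroxy-ketone tautomer creates the isopropenyl group (C10=C1) and frees the C7 alcohol, and the only enolisable hydrogen on the stereogenic side (C5–H next to the quaternary carbon) is too hindered to be removed readily, so the configuration should hold.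

Step 7
Reactants: 13 (3R)-4,4-dimethyl-3-(prop-1-en-2-yl)-6-(trimethylsilyl)hex-5-yn-1-ol
Product: 14 [(4R)-6-iodo-3,3-dimethyl-4-(prop-1-en-2-yl)hex-1-yn-1-yl]trimethylsilane
Conditions: I2, PPh3, imidazole, CH2Cl2, 0 °C
Reagents that add atoms: iodine, II
Why: Appel-type iodination of an unhindered primary alcohol is an SN2 process under buffered conditions that leave the silylalkyne and the 1,1-disubstituted alkene alone.

Step 8
Reactants: 14 [(4R)-6-iodo-3,3-dimethyl-4-(prop-1-en-2-yl)hex-1-yn-1-yl]trimethylsilane; 15 2,3-dihydrofuran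
Product: 17 [(4R)-6-(4,5-dihydrofuran-2-yl)-3,3-dimethyl-4-(prop-1-en-2-yl)hex-1-yn-1-yl]trimethylsilane, via 5-lithio-2,3-dihydrofuran 16 (not isolated)
Conditions: 15, t-BuLi, THF, −78 → 0 °C; then 14, −30 °C → rt; filtration through basic alumina
Reagents that add atoms: none
Why: α-Lithiation of the cyclic enol ether and SN2 alkylation by a primary iodide is the established route to 5-alkyl-2,3-dihydrofurans, and the ring fixes oxygen cis to C11, which becomes the alkene geometry.

Step 9
Reactants: 17 [(4R)-6-(4,5-dihydrofuran-2-yl)-3,3-dimethyl-4-(prop-1-en-2-yl)hex-1-yn-1-yl]trimethylsilane; 18 (trimethylsilyl)methylmagnesium chloride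
Product: 19 (3Z,7R)-8,8-dimethyl-7-(prop-1-en-2-yl)-10-(trimethylsilyl)-4-[(trimethylsilyl)methyl]dec-3-en-9-yn-1-ol
Conditions: 18 (3 equiv), NiCl2(PPh3)2 (10 mol %), toluene, 80 °C
Reagents that add atoms: none
Why: Nickel-catalysed Kumada-type coupling of a Grignard reagent without β-hydrogens into the enol-ether C–O bond replaces oxygen at C8 by CH2SiMe3 with retention, so C17 ends cis to C11 and the (Z)-allylsilane and the C12 alcohol are formed together.

Step 10
Reactants: 19 (3Z,7R)-8,8-dimethyl-7-(prop-1-en-2-yl)-10-(trimethylsilyl)-4-[(trimethylsilyl)methyl]dec-3-en-9-yn-1-ol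
Product: 21 [(4R,7Z)-10-iodo-3,3-dimethyl-4-(prop-1-en-2-yl)-7-[(trimethylsilyl)methyl]dec-7-en-1-yn-1-yl]trimethylsilane, via mesylate 20 (not isolated)
Conditions: MsCl, Et3N, CH2Cl2, 0 °C; then NaI, NaHCO3, acetone, 40 °C
Reagents that add atoms: sodium iodide, [Na+].[I-]
Why: Mesylation and Finkelstein displacement give the primary iodide without electrophilic iodine, which the allylsilane would not tolerate.

Step 11
Reactants: 22 methyl but-2-ynoate
Product: 23 methyl (2Z)-3-iodobut-2-enoate
Conditions: NaI, AcOH, 110 °C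
Reagents that add atoms: sodium iodide, [Na+].[I-]
Why: Conjugate hydroiodination of an ynoate in acetic acid is an anti addition and gives the (Z)-β-iodo enoate selectively.

Step 12
Reactants: 21 [(4R,7Z)-10-iodo-3,3-dimethyl-4-(prop-1-en-2-yl)-7-[(trimethylsilyl)methyl]dec-7-en-1-yn-1-yl]trimethylsilane; 23 methyl (2Z)-3-iodobut-2-enoate
Product: 25 methyl (2Z,6Z,10R)-3,11,11-trimethyl-10-(prop-1-en-2-yl)-13-(trimethylsilyl)-7-[(trimethylsilyl)methyl]trideca-2,6-dien-12-ynoate, via alkylzinc iodide 24 (not isolated)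
Conditions: Zn dust (activated), LiCl, THF, 40 °C; then 23, Pd(PPh3)4 (5 mol %), THF, rt
Reagents that add atoms: none
Why: Zinc insertion into the primary iodide and Negishi sp3–sp2 coupling with the (Z)-β-iodo enoate occur with retention at the alkene and so fix the 13Z geometry.

Step 13
Reactants: 25 methyl (2Z,6Z,10R)-3,11,11-trimethyl-10-(prop-1-en-2-yl)-13-(trimethylsilyl)-7-[(trimethylsilyl)methyl]trideca-2,6-dien-12-ynoate
Product: 26 (2Z,6Z,10R)-3,11,11-trimethyl-10-(prop-1-en-2-yl)-7-[(trimethylsilyl)methyl]trideca-2,6-dien-12-ynoic acid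
Conditions: LiOH, THF/MeOH/H2O, 40 °C; then 1 M HCl to pH 4, 0 °C
Reagents that add atoms: lithium hydroxide, [Li+].[OH-]
Why: Ester saponification and protodesilylation of the alkynylsilane are both hydroxide/methoxide reactions and occur together, while the allylic C–Si bond is stable to base.

Step 14
Reactants: 26 (2Z,6Z,10R)-3,11,11-trimethyl-10-(prop-1-en-2-yl)-7-[(trimethylsilyl)methyl]trideca-2,6-dien-12-ynoic acid
Product: 28 tri(propan-2-yl)silyl (2Z,6Z,10R)-3,11,11-trimethyl-10-(prop-1-en-2-yl)-13-{[tri(propan-2-yl)silyl]oxy}-7-[(trimethylsilyl)methyl]trideca-2,6-dien-12-ynoate, via dilithium ynolate 27 (not isolated)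
Conditions: LiHMDS (1.0 equiv), then n-BuLi (1.05 equiv), THF, −78 °C; t-BuOOLi (from t-BuOOH, LiHMDS), −78 → 0 °C; TIPSOTf (2.5 equiv), −78 → 0 °C; Et3N-deactivated silica
Reagents that add atoms: tert-butyl hydroperoxide, CC(C)(C)OO; triisopropylsilyl triflate, CC(C)[Si](OS(=O)(=O)C(F)(F)F)(C(C)C)C(C)C
Why: Oxidation of a lithium acetylide by lithium tert-butyl peroxide to the ynolate and O-silylation by a bulky silyl triflate is the established route to siloxyalkynes, and the carboxylate shields the (Z)-enoate from γ-deprotonation and is silylated in the same flask.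

Step 15
Reactants: 28 tri(propan-2-yl)silyl (2Z,6Z,10R)-3,11,11-trimethyl-10-(prop-1-en-2-yl)-13-{[tri(propan-2-yl)silyl]oxy}-7-[(trimethylsilyl)methyl]trideca-2,6-dien-12-ynoate
Product: 30 (13Z)-2-oxolabda-8(17),13-dien-15-oic acid, via enol silyl ether 29 (not isolated)
Conditions: HNTf2 (1.1 equiv, added dropwise), CH2Cl2 (0.005 M), −78 °C; Et3N; then TBAF, AcOH, THF, 0 °C
Reagents that add atoms: none
Why: Proposed new method: protonation of the ynol silyl ether at C3 gives a silyl ketenium ion that is attacked at C2 by C1 of the isopropenyl group, forming C1–C2 and ring A as a neutral enol silyl ether (C2=C3) with a tertiary cation at C10; C9 of the allylsilane then adds to C10 and the β-silyl cation at C8 loses Me3Si+ to give C8=C17 and ring B. The closest known chemistry is the Brønsted-acid carbocyclisation of siloxyalkynes onto arenes and alkenes through ketenium ions, joined here to a classical allylsilane-terminated cation–olefin cyclisation. Ring A closes 6-endo-trig at the C10=C1 alkene (in-plane attack on the ketenium carbon, C3=C2 becoming endocyclic) and ring B closes 6-endo-trig at C8=C9 through a chair. C10 is controlled by the C5 stereocentre (C6 tether equatorial on the ring-A half-chair, so C20 ends axial and the decalin trans) and C9 by the alkene geometry (C11 trans to C7 becomes equatorial, H-9 anti to C20). The step needs protonation of the ynol ether before protodesilylation of the allylsilane or protonation of the other alkenes, which the higher basicity of the oxygen-substituted alkyne, one equivalent of acid, −78 °C and high dilution should secure; since silicon and not a proton is released, the acid cannot turn over and is used stoichiometrically. Buffered fluoride then cleaves the enol silyl ether and the silyl ester (and any C3-silyl group from silyl-cation initiation) to the ketone and the acid without moving the 8(17)-alkene.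

Step 16
Reactants: 30 (13Z)-2-oxolabda-8(17),13-dien-15-oic acid
Product: 31 (13Z)-2β-hydroxylabda-8(17),13-dien-15-oic acid
Conditions: L-Selectride (2.5 equiv), THF, −78 °C; NaOH, H2O2, 0 °C; then 1 M HCl to pH 3
Reagents that add atoms: none
Why: Bulky trialkylborohydride reduction of a cyclohexanone: the first equivalent only deprotonates the acid, and hydride then reaches C2 from the α-face (equatorial attack) because the β-face is blocked by the syn-axial C20 and C19 methyls, giving the axial 2β-alcohol (2R).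

Step 17
Reactants: 31 (13Z)-2β-hydroxylabda-8(17),13-dien-15-oic acid
Product: 33 (13Z)-2β-acetoxylabda-8(17),13-dien-15-oic acid (target), via mixed anhydride 32 (not isolated)
Conditions: Ac2O, DMAP, pyridine, 40 °C; then H2O, NaHCO3, THF, rt; citric acid to pH 3
Reagents that add atoms: acetic anhydride, CC(=O)OC(C)=O
Why: DMAP-catalysed acetylation esterifies the hindered axial alcohol with retention at C2, and the mixed anhydride formed at C15 is hydrolysed at its acetyl carbonyl in the bicarbonate work-up.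

**Compound list** (cobalt carbonyls drawn as Co=C=O; the alkyne carbons bridge both cobalt atoms)

1 | 2-methylbut-3-yn-2-ol | CC(C)(O)C#C | starting material
2 | hexacarbonyl[μ-(2-methylbut-3-yn-2-ol)]dicobalt | CC(C)(O)[C]12[CH]3[Co]1(=C=O)(=C=O)(=C=O)[Co]23(=C=O)(=C=O)=C=O | intermediate
3 | (4R)-4-benzyl-1,3-oxazolidin-2-one | O=C1N[C@H](Cc2ccccc2)CO1 | starting material
4 | 4-chlorobutanoyl chloride | O=C(Cl)CCCCl | starting material
5 | (4R)-4-benzyl-3-(4-chlorobutanoyl)-1,3-oxazolidin-2-one | O=C1N(C(=O)CCCCl)[C@H](Cc2ccccc2)CO1 | intermediate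
6 | (Z)-dibutylboron enolate of 5 | CCCCB(CCCC)O/C(=C\CCCl)N1C(=O)OC[C@H]1Cc1ccccc1 | intermediate (not isolated)
7 | hexacarbonyldicobalt complex of 8 | O=C1N(C(=O)[C@@H](CCCl)C(C)(C)[C]23[CH]4[Co]2(=C=O)(=C=O)(=C=O)[Co]34(=C=O)(=C=O)=C=O)[C@H](Cc2ccccc2)CO1 | intermediate (not isolated)
8 | (4R)-4-benzyl-3-[(2S)-2-(2-chloroethyl)-3,3-dimethylpent-4-ynoyl]-1,3-oxazolidin-2-one | O=C1N(C(=O)[C@@H](CCCl)C(C)(C)C#C)[C@H](Cc2ccccc2)CO1 | intermediate
9 | (2S)-2-(2-chloroethyl)-3,3-dimethylpent-4-ynoic acid | OC(=O)[C@@H](CCCl)C(C)(C)C#C | intermediate (not isolated)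
10 | (3S)-3-(2-methylbut-3-yn-2-yl)oxolan-2-one | O=C1OCC[C@H]1C(C)(C)C#C | intermediate
11 | (3S)-2-methyl-3-[2-methyl-4-(trimethylsilyl)but-3-yn-2-yl]-2-[(trimethylsilyl)oxy]oxolane | CC1(O[Si](C)(C)C)OCC[C@H]1C(C)(C)C#C[Si](C)(C)C | intermediate (not isolated)
12 | (3S)-2-methyl-3-[2-methyl-4-(trimethylsilyl)but-3-yn-2-yl]oxolan-2-ol (anomers) | CC1(O)OCC[C@H]1C(C)(C)C#C[Si](C)(C)C | intermediate
13 | (3R)-4,4-dimethyl-3-(prop-1-en-2-yl)-6-(trimethylsilyl)hex-5-yn-1-ol | C[Si](C)(C)C#CC(C)(C)[C@H](CCO)C(C)=C | intermediate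
14 | [(4R)-6-iodo-3,3-dimethyl-4-(prop-1-en-2-yl)hex-1-yn-1-yl]trimethylsilane | C[Si](C)(C)C#CC(C)(C)[C@H](CCI)C(C)=C | intermediate
15 | 2,3-dihydrofuran | C1=COCC1 | starting material
16 | 5-lithio-2,3-dihydrofuran | [Li]C1=CCCO1 | intermediate (not isolated)
17 | [(4R)-6-(4,5-dihydrofuran-2-yl)-3,3-dimethyl-4-(prop-1-en-2-yl)hex-1-yn-1-yl]trimethylsilane | C[Si](C)(C)C#CC(C)(C)[C@H](CCC1=CCCO1)C(C)=C | intermediate
18 | (trimethylsilyl)methylmagnesium chloride | C[Si](C)(C)C[Mg]Cl | starting material
19 | (3Z,7R)-8,8-dimethyl-7-(prop-1-en-2-yl)-10-(trimethylsilyl)-4-[(trimethylsilyl)methyl]dec-3-en-9-yn-1-ol | C[Si](C)(C)C#CC(C)(C)[C@H](CC/C(C[Si](C)(C)C)=C/CCO)C(C)=C | intermediate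
20 | methanesulfonate of 19 | C[Si](C)(C)C#CC(C)(C)[C@H](CC/C(C[Si](C)(C)C)=C/CCOS(C)(=O)=O)C(C)=C | intermediate (not isolated)
21 | [(4R,7Z)-10-iodo-3,3-dimethyl-4-(prop-1-en-2-yl)-7-[(trimethylsilyl)methyl]dec-7-en-1-yn-1-yl]trimethylsilane | C[Si](C)(C)C#CC(C)(C)[C@H](CC/C(C[Si](C)(C)C)=C/CCI)C(C)=C | intermediate
22 | methyl but-2-ynoate | CC#CC(=O)OC | starting material
23 | methyl (2Z)-3-iodobut-2-enoate | C/C(I)=C/C(=O)OC | intermediate
24 | alkylzinc iodide from 21 | C[Si](C)(C)C#CC(C)(C)[C@H](CC/C(C[Si](C)(C)C)=C/CC[Zn]I)C(C)=C | intermediate (not isolated)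
25 | methyl (2Z,6Z,10R)-3,11,11-trimethyl-10-(prop-1-en-2-yl)-13-(trimethylsilyl)-7-[(trimethylsilyl)methyl]trideca-2,6-dien-12-ynoate | C[Si](C)(C)C#CC(C)(C)[C@H](CC/C(C[Si](C)(C)C)=C/CC/C(C)=C\C(=O)OC)C(C)=C | intermediate
26 | (2Z,6Z,10R)-3,11,11-trimethyl-10-(prop-1-en-2-yl)-7-[(trimethylsilyl)methyl]trideca-2,6-dien-12-ynoic acid | C#CC(C)(C)[C@H](CC/C(C[Si](C)(C)C)=C/CC/C(C)=C\C(=O)O)C(C)=C | intermediate
27 | dilithium ynolate carboxylate of 26 | [Li+].[Li+].[O-]C#CC(C)(C)[C@H](CC/C(C[Si](C)(C)C)=C/CC/C(C)=C\C(=O)[O-])C(C)=C | intermediate (not isolated)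
28 | tri(propan-2-yl)silyl (2Z,6Z,10R)-3,11,11-trimethyl-10-(prop-1-en-2-yl)-13-{[tri(propan-2-yl)silyl]oxy}-7-[(trimethylsilyl)methyl]trideca-2,6-dien-12-ynoate (key-step precursor) | CC(C)[Si](C(C)C)(C(C)C)OC#CC(C)(C)[C@H](CC/C(C[Si](C)(C)C)=C/CC/C(C)=C\C(=O)O[Si](C(C)C)(C(C)C)C(C)C)C(C)=C | intermediate
29 | tri(propan-2-yl)silyl (13Z)-2-{[tri(propan-2-yl)silyl]oxy}labda-2,8(17),13-trien-15-oate | C=C1CC[C@H]2C(C)(C)C=C(O[Si](C(C)C)(C(C)C)C(C)C)C[C@]2(C)[C@H]1CC/C(C)=C\C(=O)O[Si](C(C)C)(C(C)C)C(C)C | intermediate (not isolated)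
30 | (13Z)-2-oxolabda-8(17),13-dien-15-oic acid, (5S,9S,10S) (key-step product) | C=C1CC[C@H]2C(C)(C)CC(=O)C[C@]2(C)[C@H]1CC/C(C)=C\C(=O)O | intermediate
31 | (13Z)-2β-hydroxylabda-8(17),13-dien-15-oic acid, (2R,5S,9S,10S) | C=C1CC[C@H]2C(C)(C)C[C@@H](O)C[C@]2(C)[C@H]1CC/C(C)=C\C(=O)O | intermediate
32 | acetic (13Z)-2β-acetoxylabda-8(17),13-dien-15-oic anhydride | C=C1CC[C@H]2C(C)(C)C[C@@H](OC(C)=O)C[C@]2(C)[C@H]1CC/C(C)=C\C(=O)OC(C)=O | intermediate (not isolated)
33 | (13Z)-2β-acetoxylabda-8(17),13-dien-15-oic acid, (2R,5S,9S,10S) | C=C1CC[C@H]2C(C)(C)C[C@@H](OC(C)=O)C[C@]2(C)[C@H]1CC/C(C)=C\C(=O)O | target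

**Step count.** Total: 17 steps. Longest linear sequence: 15 steps (1 or 2, then 3–10 and 12–17).

**Steps most likely to fail**

Step 15. The allylsilane may be protodesilylated before the ynol ether is protonated. The C10 cation may lose a proton or suffer a 1,2-hydride shift from C5 before C9 reaches it. C9 may add to the other face of C10 (cis-decalin), or the exocyclic alkene may migrate under the acid. The fallback uses known chemistry, sets out from 25 and rejoins the route at 30. K2CO3 in MeOH removes only the alkynyl silyl group and gives the alkyne ester F1. Ruthenium-catalysed anti-Markovnikov hydration [CpRu(MeCN)3PF6, 5,5′-bis(trifluoromethyl)-2,2′-bipyridine, NMP/H2O] gives the C2 aldehyde F2. MeAlCl2 in CH2Cl2 at −78 °C then triggers a Prins-type cyclisation of the aldehyde onto the isopropenyl group with capture of the C10 cation by the allylsilane; both events are established cation–olefin chemistry. This gives the C2-epimeric alcohols F3, whose C2 configuration is irrelevant. Dess–Martin oxidation gives the keto ester F4, and LiOH hydrolysis gives 30.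

Step 14. Oxygen transfer to the hindered acetylide may be incomplete in the presence of the carboxylate. Excess base may γ-deprotonate the unsaturated carboxylate with erosion of 13Z, or the ynolate may be silylated on carbon. The fallback sets out from 19 and rejoins at 28; it introduces the ynol oxygen before any carbonyl group is present. MsCl/Et3N then LiCl in DMF gives the chloride F5, and K2CO3/MeOH gives the terminal alkyne F6. The conditions of step 14 (n-BuLi; t-BuOOLi; TIPSOTf) then give the siloxyalkyne chloride F7, a substrate without acidic or electrophilic sites. NaI in butanone gives the iodide F8, and zinc insertion gives the zinc reagent F9. Separately, LiOH hydrolysis of 23 gives (2Z)-3-iodobut-2-enoic acid F10, and TIPSCl/imidazole gives its silyl ester F11. Negishi coupling of F9 with F11 [Pd(PPh3)4] gives 28.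

Step 9. Oxidative addition of nickel into the hindered enol-ether C–O bond may be slow, the enol ether may hydrolyse, or alkene geometry may be partly lost. The fallback sets out from 14 and rejoins at 19. Zinc insertion gives the alkylzinc iodide F12. 3-[(tert-Butyldimethylsilyl)oxy]propanal with CBr4/PPh3 (Corey–Fuchs olefination) gives the 1,1-dibromoalkene F13. Palladium-catalysed trans-selective monoalkylation of F13 with F12 [PdCl2(DPEphos)] gives the (Z)-bromoalkene F14, with C7 trans to C11. A second, stereoretentive palladium-catalysed coupling with 18 [Pd(t-Bu3P)2] gives the silyl ether F15. AcOH/THF/H2O removes the silyl ether and gives 19.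

**Further compounds**

F1 | step 15 | methyl (2Z,6Z,10R)-3,11,11-trimethyl-10-(prop-1-en-2-yl)-7-[(trimethylsilyl)methyl]trideca-2,6-dien-12-ynoate | C#CC(C)(C)[C@H](CC/C(C[Si](C)(C)C)=C/CC/C(C)=C\C(=O)OC)C(C)=C
F2 | step 15 | methyl (2Z,6Z,10R)-3,11,11-trimethyl-13-oxo-10-(prop-1-en-2-yl)-7-[(trimethylsilyl)methyl]trideca-2,6-dienoate | O=CCC(C)(C)[C@H](CC/C(C[Si](C)(C)C)=C/CC/C(C)=C\C(=O)OC)C(C)=C
F3 | step 15 | methyl (13Z)-2-hydroxylabda-8(17),13-dien-15-oate (C2 epimers) | C=C1CC[C@H]2C(C)(C)CC(O)C[C@]2(C)[C@H]1CC/C(C)=C\C(=O)OC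
F4 | step 15 | methyl (13Z)-2-oxolabda-8(17),13-dien-15-oate | C=C1CC[C@H]2C(C)(C)CC(=O)C[C@]2(C)[C@H]1CC/C(C)=C\C(=O)OC
F5 | step 14 | [(4R,7Z)-10-chloro-3,3-dimethyl-4-(prop-1-en-2-yl)-7-[(trimethylsilyl)methyl]dec-7-en-1-yn-1-yl]trimethylsilane | C[Si](C)(C)C#CC(C)(C)[C@H](CC/C(C[Si](C)(C)C)=C/CCCl)C(C)=C
F6 | step 14 | (4R,7Z)-10-chloro-3,3-dimethyl-4-(prop-1-en-2-yl)-7-[(trimethylsilyl)methyl]dec-7-en-1-yne | C#CC(C)(C)[C@H](CC/C(C[Si](C)(C)C)=C/CCCl)C(C)=C
F7 | step 14 | {[(4R,7Z)-10-chloro-3,3-dimethyl-4-(prop-1-en-2-yl)-7-[(trimethylsilyl)methyl]dec-7-en-1-yn-1-yl]oxy}tri(propan-2-yl)silane | CC(C)[Si](C(C)C)(C(C)C)OC#CC(C)(C)[C@H](CC/C(C[Si](C)(C)C)=C/CCCl)C(C)=C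
F8 | step 14 | {[(4R,7Z)-10-iodo-3,3-dimethyl-4-(prop-1-en-2-yl)-7-[(trimethylsilyl)methyl]dec-7-en-1-yn-1-yl]oxy}tri(propan-2-yl)silane | CC(C)[Si](C(C)C)(C(C)C)OC#CC(C)(C)[C@H](CC/C(C[Si](C)(C)C)=C/CCI)C(C)=C
F9 | step 14 | alkylzinc iodide from F8 | CC(C)[Si](C(C)C)(C(C)C)OC#CC(C)(C)[C@H](CC/C(C[Si](C)(C)C)=C/CC[Zn]I)C(C)=C
F10 | step 14 | (2Z)-3-iodobut-2-enoic acid | C/C(I)=C/C(=O)O
F11 | step 14 | tri(propan-2-yl)silyl (2Z)-3-iodobut-2-enoate | C/C(I)=C/C(=O)O[Si](C(C)C)(C(C)C)C(C)C
F12 | step 9 | alkylzinc iodide from 14 | C[Si](C)(C)C#CC(C)(C)[C@H](CC[Zn]I)C(C)=C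
F13 | step 9 | tert-butyl[(4,4-dibromobut-3-en-1-yl)oxy]dimethylsilane | BrC(Br)=CCCO[Si](C)(C)C(C)(C)C
F14 | step 9 | [(4R,7Z)-7-bromo-10-{[tert-butyl(dimethyl)silyl]oxy}-3,3-dimethyl-4-(prop-1-en-2-yl)dec-7-en-1-yn-1-yl]trimethylsilane | C[Si](C)(C)C#CC(C)(C)[C@H](CC/C(Br)=C/CCO[Si](C)(C)C(C)(C)C)C(C)=C
F15 | step 9 | tert-butyldimethylsilyl ether of 19 | C[Si](C)(C)C#CC(C)(C)[C@H](CC/C(C[Si](C)(C)C)=C/CCO[Si](C)(C)C(C)(C)C)C(C)=C
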